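**The leftover.** In the ash run, 7.1% of the complex with two exchanged stands at 60.0 min, down from a top reading of 9.5% at 30.0 min. That fall gives 71.4 min for the fade half-life, the apparent first-order time of one halving of [complex with two exchanged] past its top. The birch run, from its top reading of 4.8% at 10.0 min, gives 64.3 min to its last reading but 134 min to the reading before, so at a scatter of 0.5 percentage points it does not show whether 10 equiv of leaving ligand against 2.5 equiv changes the fade.

common to all: starting complex 20 mM
- ash: incoming ligand 1.1 equiv; leaving ligand 2.5 equiv; run made earlier
- birch: incoming ligand 1.1 equiv; leaving ligand 10 equiv; run made earlier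
- flask: incoming ligand 1.10 equiv; leaving ligand 5.00 equiv; time 1.0 h

- ash (time / min: starting complex / %, complex with two exchanged / %): 8.00: 68.3, 9.4; 15.0: 62.9, 9.1; 25.0: 60.7, 9.4; 30.0: 59.4, 9.5; 40.0: 58.3, 8.4; 50.0: 57.5, 8.1; 60.0: 56.8, 7.1
- birch (time / min: starting complex / %, complex with two exchanged / %): 3.00: 85.8, 2.2; 10.0: 79.2, 4.8; 15.0: 78.6, 4.2; 25.0: 77.5, 3.9; 40.0: 76.8, 3.8; 50.0: 75.7, 3.9; 60.0: 74.8, 2.8

(readings scatter by 0.5 percentage points)

- conversion of starting complex at 1.0 h
- amount of complex with two exchanged at 1.0 h, in percent of the starting complex charged
- amount of complex with two exchanged if the flask were left three thousand times as long, in percent of the starting complex charged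



**Two extremes.** The flask's leaving ligand lies midway on a logarithmic scale between those of ash and birch, so its top is read as 6.75%. With no fade, that top stands at 1.0 h. With fade running the whole hour, 3.77% remains. The ash readings stand level within a scatter of 0.5 points from 8.00 min to 30.0 min, so the start of the fade is read no closer than that span; fading from its two ends gives 4.07% and 5.05%, and this reckoning puts the flask between them. For the long wait, 10 halvings bring the top to 0.00659%, and the wait holds 2521 fade half-lives, so this reckoning commits to nothing measurable.

**The forecast.** It gives 34.5% conversion, 4.8% at the hour and 2.2% after the long wait, the last from a ratio still falling “with no plateau”. That last value differs from the count above.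

**The flask.** It gives 35.2%, 5.28% and 0%. Its complex with two exchanged at the hour stands above the reckoned 5.05%.

    complex with two exchanged + incoming ligand ⇌ leaving ligand + complex with three exchanged (K = 3.90, k = 0.200 M⁻¹ s⁻¹)
    starting complex + incoming ligand ⇌ leaving ligand + complex with one exchanged (K = 2.20, k = 0.0710 M⁻¹ s⁻¹)
    complex with one exchanged + incoming ligand ⇌ leaving ligand + complex with two exchanged (K = 5.30, k = 0.180 M⁻¹ s⁻¹)
    complex with two exchanged → over-reaction product (k = 6.80 × 10⁻⁴ s⁻¹)

Between 0.500 h and 1.00 h, the flask's complex with two exchanged falls from 7.08% to 5.28%, a fade half-life of 70.9 min. In the neighbour flask with 3.00 equiv of leaving ligand, the line through the ash and birch tops reads 8.68%. Fading from 30.0 min with the same 71.4 min leaves 6.49%. That neighbour flask holds 6.25% at the hour.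

The earlier runs and the new flask were computed with constants of no real substance, and the scatter is random.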